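Readings and results are calculated from invented constants; scatter was added.

1. The fractions of the charge sum to one, so whatever starting material and target do not hold together is a shortfall.

| flask | starting material | gas phase | catalyst | added ligand | remark | time |
|---|---|---|---|---|---|---|
| Thursday's | 0.064 M | 3.9 mM (held) | 0.75 mM | 1.8 mM | run made earlier |  |
| Saturday's | 0.064 M | 3.9 mM (held) | 1.1 mM | 1.8 mM | run made earlier |  |
| flask | 0.064 M | 3.9 mM (held) | 1.5 mM | 1.8 mM |  | 20 min |

| run | time / min | target / % | starting material / % |
|---|---|---|---|
| Thursday's | 2.50 | 9.7 | 92.2 |
| Thursday's | 8.00 | 27.1 | 71.8 |
| Thursday's | 12.0 | 39.2 | 58.8 |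
| Thursday's | 20.0 | 54.5 | 42.2 |
| Saturday's | 1.50 | 7.5 | 91.8 |
| Saturday's | 4.00 | 23.8 | 75.3 |
| Saturday's | 8.00 | 43.0 | 56.8 |
| Saturday's | 20.0 | 68.8 | 20.9 |

(each reading ± 1 percentage point)

- at the start none of the gas phase is in solution

* how much target there is at 20 min, in percent of the starting material charged
* the change that raises the amount of target at 20 min, in percent of the starting material charged most ("none" if none brings more than 2 percentage points) (maple / birch / ash / none)
* amount of target at 20 min, in percent of the starting material charged, after maple

- maple: doubling the transfer coefficient of the gas phase, all else as stated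
- birch: doubling the amount of catalyst, all else as stated
- ash: doubling the saturation concentration of gas phase, all else as stated

2. Catalyst, gas and time fold into one number, the exposure X: the natural logarithm of one over A, the fraction of starting material left. At 20 min, X reads 0.863 on Thursday and 1.57 on Saturday, which is an apparent catalyst order of 1.56 with added ligand held at 1.8 mM. Scaled to the flask's catalyst, X is reckoned at 2.54, leaving A at 7.92%.

3. X gives starting material but not target, so one number is not enough. The second is the selectivity factor S, the shortfall divided by X minus one plus A, that sum being the exposure of the reacted fraction. Saturday gives 0.133 and Thursday 0.116. Their difference is smaller than the shift that one point of scatter makes in Thursday's value.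

4. Early on, target follows one minus A; late, the shortfall grows with X. In this reckoning the two ends join at a peak where A equals S over one plus S, read as 11.7%. The reckoning for the flask is 70.6%.

5. The flask's reckoned A lies below that peak value, so in this reckoning added exposure lowers target. Maple, birch and ash each add exposure, so the reckoned choice is none, and maple is reckoned below 70.6%, by an amount not sized here.

6. The forecast says 71% (65% to 75%), none, and 71.5% after maple, above its own 71% where this reckoning goes below: “Better transfer barely moves it”.

    catalyst + added ligand ⇌ idle complex, settled at all times (K = 12000 L mol⁻¹)
    gas phase ⇌ dissolved gas, rate k2*(csat - [dissolved gas]) (kL = 0.0550 s⁻¹)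
    starting material + dissolved gas + catalyst → catalyst + target (k = 4400 L² mol⁻² s⁻¹)
    dissolved gas + catalyst + target → catalyst + over-reaction product (k = 750 L² mol⁻² s⁻¹)

The flask gives 66.6%, the best change is none, and maple gives 62.0%. At 20.0 min the flask keeps 5.2% of its starting material, an exposure of 2.95, so S puts its over-reaction product at 26.6%; it holds 28.2%. The neighbour flask with 0.026 M of starting material keeps 2.5%, an exposure of 3.69, so S puts its over-reaction product at 36.1%; it holds 36.2%.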